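The data come from a simulation on assumed constants, and the scatter is random.

Step one. What stayed with me was the leftover. At 3.00 h the red flask still held 22.9% of its starting material, yet its target had dropped from 9.9% to 1.6% since 1.33 h. Target was disappearing while plenty of starting material stood by, so the next flask needed a stopping time.

all flasks: initiator 1 mol%

| run | starting material | reagent | remark | time |
|---|---|---|---|---|
| amber | 1.5 M | 1.4 equiv | run made earlier |  |
| red | 2.2 M | 1 equiv | run made earlier |  |
| flask | 1.5 M | 1.00 equiv |  | 2.5 h |

| run | time / h | target / % | starting material / % |
|---|---|---|---|
| amber | 0.133 | 9.6 | 86.7 |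
| amber | 0.250 | 12.9 | 77.2 |
| amber | 0.667 | 17.6 | 53.6 |
| amber | 1.33 | 13.4 | 35.3 |
| amber | 3.00 | 6.7 | 23.4 |
| red | 0.133 | 9.1 | 85.4 |
| red | 0.250 | 12.4 | 76.6 |
| red | 0.667 | 13.3 | 51.3 |
| red | 1.33 | 9.9 | 33.7 |
| red | 3.00 | 1.6 | 22.9 |

(standard deviation of a reading: 0.5 percentage points)



- time up to 2.5 h at which target stands highest
- the amount of target, in percent of the starting material charged, at that time
- earliest time at which at least nineteen twentieths of that best amount are there
- latest time at which they still are

Step two. I took the red run because its reagent equivalents are the flask's. Its target fell at 1.09 h⁻¹ while starting material averaged 28.3% of charge. That is a reading, and its last point carries the scatter. I assumed a pseudo-first-order loss that goes with the molarity of starting material. Scaled to the flask's charge, this gives the whole-charge half-life of target, the time target takes to halve with the entire charge of starting material beside it: 0.264 h. At any other fraction left, I divide it by that fraction.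

Step three. Starting material fell nearly alike in the amber and red runs, but those two held 2.10 M and 2.20 M of reagent, and the flask holds less, 1.50 M, so their agreement promised nothing for the flask. I therefore took the amber fractions as a trial and no more. At 53.6% left the half-life is 0.492 h, and at 23.4% it is 1.13 h. From 0.667 h to the longest time, that makes 1.62 to 3.73 halvings, and by my rule a flask that keeps more starting material counts more of them.

Step four. I decided to charge the flask as written and take it off by 1.33 h, not leave it standing to 2.5 h.

The forecast said 15.8% at 0.52 h, with the window from 0.36 h to 0.8 h: “The flask shares amber's concentration and red's equivalents, so I place it between them.”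

The flask gave 11.6% at 0.521 h, with the window from 0.358 h to 0.738 h. All four stand within the margins.

    first chain carrier → ended carrier (k = 3500 min⁻¹)
    starting material + target → side product (k = 0.0260 L mol⁻¹ min⁻¹)
    starting material + second chain carrier → released group + first chain carrier (k = 2.00 × 10⁵ L mol⁻¹ min⁻¹)
    2 first chain carrier → ended chains A (k = 3.30 × 10⁶ L mol⁻¹ s⁻¹)
    initiator → 2 initiating radical (k = 0.0350 min⁻¹)
    reagent + first chain carrier → target + second chain carrier (k = 40000 L mol⁻¹ min⁻¹)
    2 second chain carrier → ended chains B (k = 1.00 × 10⁶ L mol⁻¹ s⁻¹)
    starting material + initiating radical → capped initiator + first chain carrier (k = 10000 L mol⁻¹ s⁻¹)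
    crystals ⇌ released group, rate k9*(cs9 - [released group]) while solid is left; crystals form when [released group] > cs9 (solubility = 1.00 M, k = 2.30 min⁻¹)

By 0.500 h the flask's step from reagent + first chain carrier to target + second chain carrier had 69% of its turnover behind it, and the step from starting material + target to side product 31%. With 43.7% left at the end, the half-life reads 0.603 h, which counts 3.28 halvings after the best time against 2.09 seen, with 31.0% of the making still ahead at 0.500 h.

For the neighbour charged at 0.38 M, with 84.5% left at its end, the half-life reads 1.23 h, longer than the flask's. Computed, its target falls from 5.18% to 2.93%, a factor of 1.77 against the flask's 4.27.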